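**Plan**

1. The target is an achiral 2-hydroxy-1,4-benzoquinone: C1 (C=O), C2 (OH), C3 (indole A = 2-(2-methylbut-3-en-2-yl)indol-3-yl), C4 (C=O), C5 (prenyl), C6 (indole B = indol-3-yl). The oxygens on C2 and C4 are meta to each other with C3 between them, which is the substitution pattern a vinylketene and an ynol ether leave behind; this feature makes the key step possible.
2. Retrosynthesis: the C1 oxygen is removed first (late oxidation of a resorcinol C1–H). The ring is then cut at C3–C4, C1–C2 and C4–C5 into a 3-(indol-3-yl)-4-prenylcyclobutenone (supplies C4, C1, C6, C5) and an indole A siloxyalkyne (supplies C3, C2).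
3. The cyclobutenone goes back to prenylketene, ethoxyacetylene and a 3-lithioindole. The alkyne goes back to 2-(2-methylbut-3-en-2-yl)indole (from o-toluidine and a 2,2-dimethylbut-3-enoate) by way of N-protection, iodination, Sonogashira coupling and acetylide oxygenation.
4. Forward: the four-membered ring is made first, the benzene ring is the only ring closed in the key step (6π electrocyclisation), and global desilylation followed by oxidation at C1 gives the quinone.
5. Stereochemistry: the target has no stereocentre and no stereogenic alkene; the racemic sp3 carbon of the cyclobutenone is erased on aromatisation.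

Key step: step 12

Assumption: the target is treated as the drawn 2-hydroxy-1,4-quinone tautomer (it equilibrates with the 4-hydroxy-1,2-quinone form); 5-methylhex-4-enoic acid, ethoxyacetylene (hexane solution), 3-bromo-1-(triisopropylsilyl)indole, 2,2-dimethylbut-3-enoic acid, o-toluidine and ethynyltrimethylsilane are taken as purchasable; the nitrogen of indole A is carried as its SEM derivative so that the alkyne chemistry can be run with organolithium reagents.

**Route**

Step 1
Reactants: 1 5-methylhex-4-enoic acid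
Product: 2 5-methylhex-4-enoyl chloride
Conditions: (COCl)2, DMF (cat.), CH2Cl2, 0 °C to rt; concentrated and used crude
Reagents that add atoms: oxalyl chloride, O=C(Cl)C(=O)Cl
Why: Acyl chloride formation through the DMF-derived chloroiminium catalyst needs neither strong acid nor heat, so the trisubstituted alkene should survive.

Step 2
Reactants: 2 5-methylhex-4-enoyl chloride; 3 ethoxyacetylene
Product: 5 3-ethoxy-4-(3-methylbut-2-enyl)cyclobut-2-en-1-one (racemic), via prenylketene 4 (not isolated)
Conditions: Et3N (1.2 equiv), Et2O, 0 °C to rt, 2 added slowly to 3 (2.5 equiv)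
Reagents that add atoms: none
Why: Et3N dehydrochlorinates 2 to aldoketene 4, which the electron-rich alkyne traps in a thermal ketene–alkyne [2+2] cycloaddition whose polarity (ketene carbonyl carbon to the unsubstituted alkyne carbon) puts ethoxy at C3 and the prenyl-bearing sp3 carbon at C4, the excess of 3 outrunning ketene dimerisation.

Step 3
Reactants: 6 3-bromo-1-(triisopropylsilyl)-1H-indole; 5 3-ethoxy-4-(3-methylbut-2-enyl)cyclobut-2-en-1-one
Product: 9 4-(3-methylbut-2-enyl)-3-[1-(triisopropylsilyl)indol-3-yl]cyclobut-2-en-1-one (racemic), via 3-lithioindole 7 (not isolated), via lithium carbinolate 8 (not isolated)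
Conditions: t-BuLi (2.0 equiv), THF, −78 °C; 5, −78 °C; then 1 M HCl, THF, 0 °C
Reagents that add atoms: water, O
Why: Bromine–lithium exchange gives 3-lithioindole 7, held at C3 by the bulky N-silyl group, which adds 1,2 to the vinylogous ester carbonyl of 5 (enolisation of a cyclobutenone being disfavoured) to give carbinolate 8, and dilute acid then ionises the doubly stabilised tertiary carbinol and hydrolyses the enol ether with 1,3-carbonyl transposition (Stork–Danheiser-type sequence), so the indolyl group ends at C3 and the prenyl-bearing carbon at C4.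

Step 4
Reactants: 10 2,2-dimethylbut-3-enoic acid
Product: 11 methyl 2,2-dimethylbut-3-enoate
Conditions: MeI, K2CO3, DMF, rt; pentane extraction, distillation
Reagents that add atoms: iodomethane, CI
Why: SN2 O-methylation of the potassium carboxylate avoids the acid of a Fischer esterification next to the tertiary allylic centre.

Step 5
Reactants: 12 o-toluidine (2-methylaniline)
Product: 13 N-(trimethylsilyl)-2-methylaniline
Conditions: n-BuLi (1.0 equiv), THF, −78 to 0 °C; Me3SiCl; distillation
Reagents that add atoms: chlorotrimethylsilane, C[Si](C)(C)Cl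
Why: N-lithiation of the aniline and trapping with Me3SiCl gives the mono-N-silyl aniline needed as the aza-Peterson partner in the next step.

Step 6
Reactants: 13 N-(trimethylsilyl)-2-methylaniline; 11 methyl 2,2-dimethylbut-3-enoate
Product: 16 2-(2-methylbut-3-en-2-yl)-1H-indole, via dilithio toluidine 14 (not isolated), via lithio amino ketone 15 (not isolated)
Conditions: n-BuLi (2.2 equiv), hexane, reflux; then 11, THF, −78 °C to rt
Reagents that add atoms: none
Why: In the Smith modification of the Madelung indole synthesis the N,C-dilithio species 14 is acylated at its benzylic carbon by the non-enolisable ester, and the N-silyl amide of ketone 15 then adds to the carbonyl and expels Me3SiOLi (aza-Peterson olefination) to give the 2-tert-alkylindole without acid or high temperature.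

Step 7
Reactants: 16 2-(2-methylbut-3-en-2-yl)-1H-indole
Product: 17 2-(2-methylbut-3-en-2-yl)-1-{[2-(trimethylsilyl)ethoxy]methyl}-1H-indole
Conditions: NaH, DMF, 0 °C; Me3SiCH2CH2OCH2Cl, 0 °C to rt
Reagents that add atoms: 2-(trimethylsilyl)ethoxymethyl chloride, C[Si](C)(C)CCOCCl
Why: N-alkylation of the sodium indolide with the unhindered, highly reactive chloromethyl ether should proceed despite the tertiary neighbour and masks the N–H for the organolithium steps while staying fluoride-labile.

Step 8
Reactants: 17 2-(2-methylbut-3-en-2-yl)-1-{[2-(trimethylsilyl)ethoxy]methyl}-1H-indole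
Product: 18 3-iodo-2-(2-methylbut-3-en-2-yl)-1-{[2-(trimethylsilyl)ethoxy]methyl}-1H-indole
Conditions: N-iodosuccinimide (1.05 equiv), DMF, 0 °C, dark
Reagents that add atoms: N-iodosuccinimide, O=C1CCC(=O)N1I
Why: Electrophilic aromatic iodination takes the only free and most nucleophilic pyrrole position, C3, far faster than iodine adds to the monosubstituted alkene.

Step 9
Reactants: 18 3-iodo-2-(2-methylbut-3-en-2-yl)-1-{[2-(trimethylsilyl)ethoxy]methyl}-1H-indole; 19 ethynyltrimethylsilane
Product: 20 2-(2-methylbut-3-en-2-yl)-1-{[2-(trimethylsilyl)ethoxy]methyl}-3-[(trimethylsilyl)ethynyl]-1H-indole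
Conditions: PdCl2(PPh3)2 (5 mol%), CuI (10 mol%), Et3N, THF, 50 °C
Reagents that add atoms: none
Why: Sonogashira coupling of the aryl iodide with the slim terminal alkyne tolerates the ortho tertiary group, and fast transmetalation from the copper acetylide should outrun any Heck-type reaction with the pendant vinyl group.

Step 10
Reactants: 20 2-(2-methylbut-3-en-2-yl)-1-{[2-(trimethylsilyl)ethoxy]methyl}-3-[(trimethylsilyl)ethynyl]-1H-indole
Product: 21 3-ethynyl-2-(2-methylbut-3-en-2-yl)-1-{[2-(trimethylsilyl)ethoxy]methyl}-1H-indole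
Conditions: K2CO3, MeOH/THF, rt
Reagents that add atoms: none
Why: Base-mediated methanolysis of the alkynyl C–Si bond (protodesilylation) leaves the N-SEM group and both alkenes untouched.

Step 11
Reactants: 21 3-ethynyl-2-(2-methylbut-3-en-2-yl)-1-{[2-(trimethylsilyl)ethoxy]methyl}-1H-indole
Product: 24 2-(2-methylbut-3-en-2-yl)-3-[(triisopropylsiloxy)ethynyl]-1-{[2-(trimethylsilyl)ethoxy]methyl}-1H-indole, via lithium acetylide 22 (not isolated), via lithium ynolate 23 (not isolated)
Conditions: n-BuLi (1.05 equiv), THF, −78 °C; LiOOt-Bu (from t-BuOOH and LiN(SiMe3)2, THF, −78 °C), −78 to 0 °C; i-Pr3SiOTf, −78 to 0 °C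
Reagents that add atoms: tert-butyl hydroperoxide, CC(C)(C)OO; triisopropylsilyl trifluoromethanesulfonate, CC(C)[Si](OS(=O)(=O)C(F)(F)F)(C(C)C)C(C)C
Why: Lithium acetylide 22 attacks the electrophilic peroxide oxygen of LiOOt-Bu to give lithium ynolate 23 with loss of LiOt-Bu, and the hard silyl triflate then silylates the ynolate on oxygen, the bulky triisopropylsilyl group giving an ynol ether that should tolerate rapid chromatography on base-washed silica (acetylide oxidation to an ynolate followed by O-silylation).

Step 12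
Reactants: 9 4-(3-methylbut-2-enyl)-3-[1-(triisopropylsilyl)indol-3-yl]cyclobut-2-en-1-one; 24 2-(2-methylbut-3-en-2-yl)-3-[(triisopropylsiloxy)ethynyl]-1-{[2-(trimethylsilyl)ethoxy]methyl}-1H-indole
Product: 29 2-[2-(2-methylbut-3-en-2-yl)-1-{[2-(trimethylsilyl)ethoxy]methyl}indol-3-yl]-6-(3-methylbut-2-enyl)-5-[1-(triisopropylsilyl)indol-3-yl]-3-(triisopropylsiloxy)phenol, via vinylketene 25 (not isolated), via vinylcyclobutenone 26 (not isolated), via dienylketene 27 (not isolated), via cyclohexadienone 28 (not isolated)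
Conditions: 24 (1.3 equiv), toluene, 80 °C then 110 °C, argon, sealed tube
Reagents that add atoms: none
Why: Heating opens cyclobutenone 9 by 4π electrocyclic cleavage of its C1–C4 bond to vinylketene 25, whose ketene C=C adds [2+2] to ynol ether 24 to give vinylcyclobutenone 26; this reopens reversibly to dienylketene 27, which closes by thermal 6π electrocyclisation to cyclohexadienone 28 and enolises to phenol 29 (Danheiser benzannulation of a cyclobutenone with a siloxyalkyne). The one new ring, the benzene ring, is closed by this disrotatory 6π electrocyclisation, which joins the former ketene carbon to the prenyl-bearing carbon, while the other two new bonds (ketene carbon to the indolyl-bearing alkyne carbon, siloxy carbon to the ketene α-carbon) come from the [2+2] step. No stereocentre is created, and the racemic sp3 centre of 9 is lost on aromatisation. The step needs regioselectivity in the [2+2] addition, and the polarisation of the ynol ether secures it: the nucleophilic carbon carrying indole A attacks the electrophilic ketene carbonyl carbon, so the siloxy carbon ends meta to the new phenol with indole A between the two oxygens. Chemoselectivity rests on the neutral, reagent-free conditions, which leave both prenyl-type alkenes and the N–Si, N–CH2O and O–Si bonds alone, on outward rotation of the prenyl-bearing carbon during ring opening, which places that chain outside the closing triene, and on the crowded position of the new phenol, which makes it a poor trap for ketene.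

Step 13
Reactants: 29 2-[2-(2-methylbut-3-en-2-yl)-1-{[2-(trimethylsilyl)ethoxy]methyl}indol-3-yl]-6-(3-methylbut-2-enyl)-5-[1-(triisopropylsilyl)indol-3-yl]-3-(triisopropylsiloxy)phenol
Product: 30 5-(1H-indol-3-yl)-2-[2-(2-methylbut-3-en-2-yl)-1H-indol-3-yl]-4-(3-methylbut-2-enyl)benzene-1,3-diol
Conditions: Bu4NF (8 equiv), H2NCH2CH2NH2, THF, rt then 65 °C, argon; used at once
Reagents that add atoms: none
Why: Fluoride cleaves the Si–O and Si–N bonds at room temperature and, on warming, triggers fragmentation of the SEM group to ethene, formaldehyde and the indolide, ethylenediamine removing the formaldehyde before it can hydroxymethylate the free ring position (fluoride-mediated global desilylation).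

Step 14
Reactants: 30 5-(1H-indol-3-yl)-2-[2-(2-methylbut-3-en-2-yl)-1H-indol-3-yl]-4-(3-methylbut-2-enyl)benzene-1,3-diol
Product: 31 CNP0134649.0, 2-hydroxy-5-(1H-indol-3-yl)-3-[2-(2-methylbut-3-en-2-yl)-1H-indol-3-yl]-6-(3-methylbut-2-enyl)cyclohexa-2,5-diene-1,4-dione
Conditions: ON(SO3K)2 (2.5 equiv), KH2PO4 buffer, acetone/H2O, 0 °C to rt
Reagents that add atoms: potassium nitrosodisulfonate, [K+].[K+].[O]N(S(=O)(=O)[O-])S(=O)(=O)[O-]
Why: In the Teuber oxidation one equivalent of ON(SO3K)2 abstracts a phenolic hydrogen and a second couples at the single unsubstituted ring carbon of 30, which is para to one oxygen and ortho to the other, so that loss of HN(SO3K)2 gives the same 2-hydroxy-1,4-benzoquinone whichever phenoxyl forms first, while the buffered radical oxidant should be too mild to attack the alkenes or the indole rings at a competitive rate.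

**Compound list**

1 | 5-methylhex-4-enoic acid | CC(C)=CCCC(=O)O | starting material
2 | 5-methylhex-4-enoyl chloride | CC(C)=CCCC(=O)Cl | intermediate
3 | ethoxyacetylene (ethoxyethyne) | CCOC#C | starting material
4 | prenylketene (5-methylhexa-1,4-dien-1-one) | CC(C)=CCC=C=O | intermediate
5 | 3-ethoxy-4-(3-methylbut-2-enyl)cyclobut-2-en-1-one, racemic | CCOC1=CC(=O)C1CC=C(C)C | intermediate
6 | 3-bromo-1-(triisopropylsilyl)-1H-indole | CC(C)[Si](C(C)C)(C(C)C)n1cc(Br)c2ccccc21 | starting material
7 | 3-lithio-1-(triisopropylsilyl)indole | [Li]c1cn([Si](C(C)C)(C(C)C)C(C)C)c2ccccc12 | intermediate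
8 | lithium 3-ethoxy-4-(3-methylbut-2-enyl)-1-[1-(triisopropylsilyl)indol-3-yl]cyclobut-2-en-1-olate, racemic mixture of diastereomers | CCOC1=CC(O[Li])(c2cn([Si](C(C)C)(C(C)C)C(C)C)c3ccccc23)C1CC=C(C)C | intermediate
9 | 4-(3-methylbut-2-enyl)-3-[1-(triisopropylsilyl)indol-3-yl]cyclobut-2-en-1-one, racemic | O=C1C=C(c2cn([Si](C(C)C)(C(C)C)C(C)C)c3ccccc23)C1CC=C(C)C | intermediate
10 | 2,2-dimethylbut-3-enoic acid | C=CC(C)(C)C(=O)O | starting material
11 | methyl 2,2-dimethylbut-3-enoate | C=CC(C)(C)C(=O)OC | intermediate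
12 | o-toluidine (2-methylaniline) | Cc1ccccc1N | starting material
13 | N-(trimethylsilyl)-2-methylaniline | Cc1ccccc1N[Si](C)(C)C | intermediate
14 | N-lithio-N-(trimethylsilyl)-2-(lithiomethyl)aniline | [Li]Cc1ccccc1N([Li])[Si](C)(C)C | intermediate
15 | N-lithio derivative of 3,3-dimethyl-1-{2-[(trimethylsilyl)amino]phenyl}pent-4-en-2-one | C=CC(C)(C)C(=O)Cc1ccccc1N([Li])[Si](C)(C)C | intermediate
16 | 2-(2-methylbut-3-en-2-yl)-1H-indole | C=CC(C)(C)c1cc2ccccc2[nH]1 | intermediate
17 | 2-(2-methylbut-3-en-2-yl)-1-{[2-(trimethylsilyl)ethoxy]methyl}-1H-indole | C=CC(C)(C)c1cc2ccccc2n1COCC[Si](C)(C)C | intermediate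
18 | 3-iodo-2-(2-methylbut-3-en-2-yl)-1-{[2-(trimethylsilyl)ethoxy]methyl}-1H-indole | C=CC(C)(C)c1c(I)c2ccccc2n1COCC[Si](C)(C)C | intermediate
19 | ethynyltrimethylsilane | C#C[Si](C)(C)C | starting material
20 | 2-(2-methylbut-3-en-2-yl)-1-{[2-(trimethylsilyl)ethoxy]methyl}-3-[(trimethylsilyl)ethynyl]-1H-indole | C=CC(C)(C)c1c(C#C[Si](C)(C)C)c2ccccc2n1COCC[Si](C)(C)C | intermediate
21 | 3-ethynyl-2-(2-methylbut-3-en-2-yl)-1-{[2-(trimethylsilyl)ethoxy]methyl}-1H-indole | C=CC(C)(C)c1c(C#C)c2ccccc2n1COCC[Si](C)(C)C | intermediate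
22 | lithium acetylide of 21 | C=CC(C)(C)c1c(C#C[Li])c2ccccc2n1COCC[Si](C)(C)C | intermediate
23 | lithium 2-[2-(2-methylbut-3-en-2-yl)-1-{[2-(trimethylsilyl)ethoxy]methyl}indol-3-yl]ethynolate | C=CC(C)(C)c1c(C#CO[Li])c2ccccc2n1COCC[Si](C)(C)C | intermediate
24 | 2-(2-methylbut-3-en-2-yl)-3-[(triisopropylsiloxy)ethynyl]-1-{[2-(trimethylsilyl)ethoxy]methyl}-1H-indole | CC(C)[Si](OC#Cc1c(C(C)(C)C=C)n(COCC[Si](C)(C)C)c2ccccc12)(C(C)C)C(C)C | intermediate
25 | 7-methyl-3-[1-(triisopropylsilyl)indol-3-yl]octa-1,3,6-trien-1-one (vinylketene, prenyl chain trans to the ketene arm) | O=C=C/C(c1cn([Si](C(C)C)(C(C)C)C(C)C)c2ccccc12)=C/CC=C(C)C | intermediate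
26 | 2-(SEM-indole A)-3-(triisopropylsiloxy)-4-{5-methyl-1-[1-(triisopropylsilyl)indol-3-yl]hexa-1,4-dienyl}cyclobut-2-en-1-one, racemic | O=C1C(c2c(C(C)(C)C=C)n(COCC[Si](C)(C)C)c3ccccc23)=C(O[Si](C(C)C)(C(C)C)C(C)C)C1/C(c1cn([Si](C(C)C)(C(C)C)C(C)C)c2ccccc12)=C/CC=C(C)C | intermediate
27 | 2-(SEM-indole A)-9-methyl-5-[1-(triisopropylsilyl)indol-3-yl]-3-(triisopropylsiloxy)deca-1,3,5,8-tetraen-1-one (dienylketene, the geometry that can cyclise) | O=C=C(c1c(C(C)(C)C=C)n(COCC[Si](C)(C)C)c2ccccc12)/C(O[Si](C(C)C)(C(C)C)C(C)C)=C\C(c1cn([Si](C(C)C)(C(C)C)C(C)C)c2ccccc12)=C\CC=C(C)C | intermediate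
28 | 2-(SEM-indole A)-6-(3-methylbut-2-enyl)-5-[1-(triisopropylsilyl)indol-3-yl]-3-(triisopropylsiloxy)cyclohexa-2,4-dien-1-one, racemic | O=C1C(c2c(C(C)(C)C=C)n(COCC[Si](C)(C)C)c3ccccc23)=C(O[Si](C(C)C)(C(C)C)C(C)C)C=C(c2cn([Si](C(C)C)(C(C)C)C(C)C)c3ccccc23)C1CC=C(C)C | intermediate
29 | 2-[2-(2-methylbut-3-en-2-yl)-1-{[2-(trimethylsilyl)ethoxy]methyl}indol-3-yl]-6-(3-methylbut-2-enyl)-5-[1-(triisopropylsilyl)indol-3-yl]-3-(triisopropylsiloxy)phenol | Oc1c(CC=C(C)C)c(c2cn([Si](C(C)C)(C(C)C)C(C)C)c3ccccc23)cc(O[Si](C(C)C)(C(C)C)C(C)C)c1-c1c(C(C)(C)C=C)n(COCC[Si](C)(C)C)c2ccccc12 | intermediate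
30 | 5-(1H-indol-3-yl)-2-[2-(2-methylbut-3-en-2-yl)-1H-indol-3-yl]-4-(3-methylbut-2-enyl)benzene-1,3-diol | Oc1c(CC=C(C)C)c(c2c[nH]c3ccccc23)cc(O)c1-c1c(C(C)(C)C=C)[nH]c2ccccc12 | intermediate
31 | CNP0134649.0, 2-hydroxy-5-(1H-indol-3-yl)-3-[2-(2-methylbut-3-en-2-yl)-1H-indol-3-yl]-6-(3-methylbut-2-enyl)cyclohexa-2,5-diene-1,4-dione | C=CC(C)(C)c1[nH]c2ccccc2c1C1=C(O)C(=O)C(c2c[nH]c3ccccc23)=C(CC=C(C)C)C1=O | target

("SEM-indole A" in 26–28 stands for 2-(2-methylbut-3-en-2-yl)-1-{[2-(trimethylsilyl)ethoxy]methyl}indol-3-yl.)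

**Step count**

Total steps: 14. Longest linear sequence: 10 steps (5, 6, 7, 8, 9, 10, 11, 12, 13, 14; equally 4, 6–14). The cyclobutenone arm (steps 1–3) joins at step 12.

**Steps most likely to fail, with fallbacks**

Step 12. The silyl ynol ether may be consumed before the cyclobutenone has opened (1,3-shift of silicon from oxygen to carbon giving a silylketene, or protodesilylation), or the [2+2] addition may be slow enough for the vinylketene to dimerise. The fallback keeps the same ring construction but uses an ethyl ynol ether, the original alkoxyalkyne partner of this benzannulation, and changes the endgame accordingly. It sets out from iodide 18. Negishi coupling with (ethoxyethynyl)zinc chloride (from ethoxyacetylene 3, n-BuLi and ZnCl2; Pd(PPh3)4, THF, rt) should give 3-(ethoxyethynyl)-2-(2-methylbut-3-en-2-yl)-1-SEM-indole F1. Heating F1 with cyclobutenone 9 in toluene at 80 °C, below the retro-ene threshold of ethyl ynol ethers, should give by the same cascade the resorcinol monoethyl ether F2. Bu4NF with ethylenediamine then frees both indole nitrogens to give the N-unprotected ethoxyphenol F3. ON(SO3K)2 oxidises the free phenol at its open para position to the 2-ethoxy-1,4-benzoquinone F4, and aqueous NaOH in ethanol hydrolyses this vinylogous ester, so the sequence comes back to the route at target 31.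

Step 11. Oxygen transfer from the peroxide to the acetylide may be incomplete, the peroxide may attack the electron-rich indole, or the ynolate may be protonated during silylation and work-up. The fallback reaches the same ynolate by a Kowalski rearrangement and avoids the peroxide. It sets out from the N-SEM indole 17. C3 acylation with dibromoacetyl chloride (pyridine, CH2Cl2, 0 °C) gives the 3-(dibromoacetyl)indole F5. Its enolate (LiN(SiMe3)2, THF, −78 °C) undergoes bromine–lithium exchange with n-BuLi and 1,2-shift of the indolyl group on warming to 0 °C, giving lithium ynolate 23. Silylation with i-Pr3SiOTf as in step 11 brings the sequence back to the route at 24.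

Step 14. Radical oxidation of the free N–H indoles (C3 of indole A, C2 of indole B) or oxidative coupling of the very electron-rich resorcinol may compete with quinone formation. The fallback moves the oxidation ahead of the unmasking. It sets out from phenol 29, in which both indole nitrogens are still blocked and the only free phenol has a single open para position. Co(salen) under O2 in DMF should give the 2-(triisopropylsiloxy)-1,4-benzoquinone F6. Bu4NF in THF, here without the diamine since the fully substituted quinone offers no position for hydroxymethylation and a primary amine would add to it, then removes the O-silyl, N-silyl and SEM groups, and acidic work-up of the base-stable hydroxyquinone anion brings the sequence back to the route at target 31.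

**Further compounds**

F1 | step 12 | 3-(ethoxyethynyl)-2-(2-methylbut-3-en-2-yl)-1-{[2-(trimethylsilyl)ethoxy]methyl}-1H-indole | CCOC#Cc1c(C(C)(C)C=C)n(COCC[Si](C)(C)C)c2ccccc12
F2 | step 12 | 3-ethoxy-2-[2-(2-methylbut-3-en-2-yl)-1-{[2-(trimethylsilyl)ethoxy]methyl}indol-3-yl]-6-(3-methylbut-2-enyl)-5-[1-(triisopropylsilyl)indol-3-yl]phenol | CCOc1cc(c2cn([Si](C(C)C)(C(C)C)C(C)C)c3ccccc23)c(CC=C(C)C)c(O)c1-c1c(C(C)(C)C=C)n(COCC[Si](C)(C)C)c2ccccc12
F3 | step 12 | 3-ethoxy-5-(1H-indol-3-yl)-2-[2-(2-methylbut-3-en-2-yl)-1H-indol-3-yl]-6-(3-methylbut-2-enyl)phenol | CCOc1cc(c2c[nH]c3ccccc23)c(CC=C(C)C)c(O)c1-c1c(C(C)(C)C=C)[nH]c2ccccc12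
F4 | step 12 | 2-ethoxy-5-(1H-indol-3-yl)-3-[2-(2-methylbut-3-en-2-yl)-1H-indol-3-yl]-6-(3-methylbut-2-enyl)cyclohexa-2,5-diene-1,4-dione | CCOC1=C(c2c(C(C)(C)C=C)[nH]c3ccccc23)C(=O)C(CC=C(C)C)=C(c2c[nH]c3ccccc23)C1=O
F5 | step 11 | 2,2-dibromo-1-[2-(2-methylbut-3-en-2-yl)-1-{[2-(trimethylsilyl)ethoxy]methyl}indol-3-yl]ethan-1-one | C=CC(C)(C)c1c(C(=O)C(Br)Br)c2ccccc2n1COCC[Si](C)(C)C
F6 | step 14 | 3-[2-(2-methylbut-3-en-2-yl)-1-{[2-(trimethylsilyl)ethoxy]methyl}indol-3-yl]-6-(3-methylbut-2-enyl)-5-[1-(triisopropylsilyl)indol-3-yl]-2-(triisopropylsiloxy)cyclohexa-2,5-diene-1,4-dione | CC(C)[Si](OC1=C(c2c(C(C)(C)C=C)n(COCC[Si](C)(C)C)c3ccccc23)C(=O)C(CC=C(C)C)=C(c2cn([Si](C(C)C)(C(C)C)C(C)C)c3ccccc23)C1=O)(C(C)C)C(C)C
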